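**Retrosynthetic overview**

1. The target is 3-bromolabda-7,14-dien-13-ol with (3R,5S,9S,10S,13R) configuration. The C9–C11 bond is cut to a bicyclic C7-keto-Δ8(9) enone and a C11–C16 Grignard reagent made from (R)-linalool; conjugate addition anti to the axial C20 methyl sets C9, and the C7 enol triflate is then reduced to the C7=C8 alkene.
2. Ring B (C5–C10) is cut at C8=C9 (ring-closing metathesis) and C7–C8 (isopropenyl addition). The equatorial C3 bromide comes from radical (hydrogen-atom-transfer) hydrogenation of a C2=C3 bromoalkene held in a trans-fused C9/C7 lactone, a temporary tether that locks the ring A chair.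
3. Ring A is cut across C4–C5 and C1–C10 by an enantioselective Diels–Alder reaction of an amino siloxy diene with an (E)-2-methyl enal. The plan rests on the vicinal pair in ring A: quaternary C10 (C20 methyl and C9) next to C5 (H and C6), with C9 trans to C6. This pair is the α,β-pair of the (E)-enal, whose formyl carbon is C9.
4. Ring order: ring A (step 2), lactone tether ring (steps 3–4, opened in steps 9–10), ring B (step 13).

Key step: step 2

Remark 1: labdane numbering is used for all intermediates (ring A = C1–C5, C10; ring B = C5–C10; C20 = angular methyl; side chain C11–C16).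
Remark 2: the basic dialkylamino diene and its amine cycloadduct would bind a cationic metal Lewis acid, so the cycloaddition is run with a chiral diol (hydrogen-bond) catalyst. The (4R,5R) antipode is assumed to open the C2-Re (C3-Si) face of enal 3; if the sense is opposite, the (4S,5S) antipode is used.

**Route**

Step 1
Reactants: 1 3-(tert-butyldimethylsilyloxy)propanal; 2 2-(triphenylphosphoranylidene)propanal
Product: 3 (E)-5-(tert-butyldimethylsilyloxy)-2-methylpent-2-enal
Conditions: toluene, 90 °C
Reagents that add atoms: none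
Why: Wittig olefination with a stabilised formyl ylide should give the (E)-trisubstituted enal, formyl trans to the silyloxyethyl chain.

Step 2
Reactants: 3 (E)-5-(tert-butyldimethylsilyloxy)-2-methylpent-2-enal; 4 (E)-1-(dimethylamino)-3-(tert-butyldimethylsilyloxy)buta-1,3-diene
Product: 6 (4S,5R)-4-formyl-4-methyl-5-[2-(tert-butyldimethylsilyloxy)ethyl]cyclohex-2-en-1-one, via cycloadduct 5 (not isolated)
Conditions: (4R,5R)-2,2-dimethyl-α,α,α′,α′-tetra(1-naphthyl)-1,3-dioxolane-4,5-dimethanol (1-naphthyl TADDOL, 20 mol %), toluene, −40 °C; then AcCl, CH2Cl2, −78 °C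
Reagents that add atoms: none
Why: This is a hydrogen-bond-catalysed Diels–Alder reaction, the closest known case being the TADDOL-promoted cycloaddition of this diene with 2-substituted acroleins: one diol hydroxyl binds the formyl oxygen of 3 and lowers its LUMO, and the diene adds in a concerted, asynchronous [4+2] step in which its CH2 terminus bonds to C5 ahead of the C1–C10 bond. Ring A closes in this single suprafacial cycloaddition (six-membered, bonds C4–C5 and C1–C10), and acetyl chloride then N-acylates the amine of 5, which leaves together with the enol silyl group to unveil the C1=C2–C3=O enone. The relative configuration at C5 and C10 (C9 formyl trans to the C6 arm) is fixed by the (E) geometry of 3, which the suprafacial addition preserves. The absolute configuration comes from the chiral diol, whose naphthyl groups shield one face of the bound enal so that the diene enters on the C2-Re (C3-Si) face. Regiochemistry follows from the matched donors (amino and siloxy groups both push to the diene CH2 terminus) and the formyl-activated β-carbon. The step needs periselectivity for C=C over the formyl C=O (hetero-Diels–Alder), which the α-methyl branch and the conjugation of the formyl group favour, and the amino-bearing centre of 5 is of no consequence because it is lost.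

Step 3
Reactants: 6 (4S,5R)-4-formyl-4-methyl-5-[2-(tert-butyldimethylsilyloxy)ethyl]cyclohex-2-en-1-one
Product: 8 trans-fused lactol (C9 hemiacetal closed by the C7 oxygen; ring A enone; anomers), via hydroxy aldehyde 7 (not isolated)
Conditions: 48 % aq. HF, MeCN, 0 °C
Reagents that add atoms: none
Why: Acidic fluoride desilylation frees the C7 hydroxyl, which should close onto the neopentyl C9 aldehyde as a six-membered hemiacetal with both arms equatorial on ring A; the anomeric centre forms as a mixture and is removed in step 4.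

Step 4
Reactants: 8 trans-fused lactol
Product: 9 (4aR,8aS)-8a-methyl-4,4a,5,8a-tetrahydro-1H-isochromene-1,6(3H)-dione (trans-fused lactone enone)
Conditions: TEMPO (10 mol %), PhI(OAc)2, CH2Cl2, rt
Reagents that add atoms: none
Why: Oxoammonium (TEMPO) oxidation of a lactol to the lactone, which has no α-hydrogen (C10 is quaternary) and ties C9 to C7 in a rigid trans-fused bicycle.

Step 5
Reactants: 9 trans-fused lactone enone
Product: 11 (4aR,8aR)-5,5,8a-trimethyl-4,4a,5,8a-tetrahydro-1H-isochromene-1,6(3H)-dione (C4 gem-dimethyl lactone enone), via monomethyl ketone 10 (not isolated)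
Conditions: KOt-Bu (3 equiv), MeI (6 equiv), THF/t-BuOH, 0 °C → rt
Reagents that add atoms: iodomethane, CI
Why: Exhaustive enolate alkylation, possible because C4 is the only enolisable carbon (C10 is quaternary, C2 is vinylic, the lactone has no α-hydrogen), so the cross-conjugated enolate is methylated twice at C4.

Step 6
Reactants: 11 C4 gem-dimethyl lactone enone
Product: 13 C2=C3 enol triflate of the lactone (triflate on C3), via lithium enolate 12 (not isolated)
Conditions: LiBH(s-Bu)3 (1.1 equiv), THF, −78 °C; then PhNTf2, −78 °C → rt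
Reagents that add atoms: N-phenylbis(trifluoromethanesulfonimide), O=S(=O)(N(c1ccccc1)S(=O)(=O)C(F)(F)F)C(F)(F)F
Why: Reductive triflation: conjugate hydride addition to the β-unsubstituted enone (1,2-attack is blocked by the C4 gem-dimethyl group) gives the C2=C3 enolate regiospecifically, which is trapped on oxygen.

Step 7
Reactants: 13 C2=C3 enol triflate
Product: 14 C2=C3 alkenyl bromide (bromine on C3) of the trans-fused lactone
Conditions: Ni(OAc)2·4H2O (10 mol %), Zn (20 mol %), 1,5-cyclooctadiene, LiBr (2 equiv), DMA/THF, rt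
Reagents that add atoms: lithium bromide, [Li+].[Br-]
Why: Nickel-catalysed triflate-to-bromide exchange of an enol triflate (oxidative addition of zerovalent nickel to the C–O bond, anion exchange, reductive elimination) keeps the double-bond position.

Step 8
Reactants: 14 C2=C3 alkenyl bromide
Product: 15 bromo lactone (6-bromo-5,5,8a-trimethyloctahydro-1H-isochromen-1-one; trans-fused; bromine equatorial, C3 R)
Conditions: Co(acac)2 (25 mol %), t-BuOOH (25 mol %), Et3SiH, 1,4-cyclohexadiene, n-PrOH, rt
Reagents that add atoms: none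
Why: Cobalt-hydride hydrogen-atom-transfer hydrogenation of an alkenyl bromide (Mukaiyama-type radical hydrogenation): H• adds to C2, and the α-bromo C3 radical, held in the rigid trans-fused chair, should take its hydrogen from 1,4-cyclohexadiene on the axial face opposite the axial C4 methyl and C20, leaving bromine equatorial (3R).

Step 9
Reactants: 15 bromo lactone
Product: 16 bromo lactol (C9 hemiacetal; anomers)
Conditions: i-Bu2AlH, CH2Cl2, −78 °C
Reagents that add atoms: none
Why: Partial hydride reduction of the hindered lactone stops at the lactol because the tetrahedral aluminate is stable at −78 °C.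

Step 10
Reactants: 16 bromo lactol
Product: 18 monocyclic hydroxy alkene (ring A with C10 methyl and vinyl, C5 2-hydroxyethyl trans to vinyl, C4 gem-dimethyl, C3 equatorial bromide), via open-chain hydroxy aldehyde 17 (not isolated)
Conditions: Ph3PCH3Br, KOt-Bu, THF, 0 → 40 °C
Reagents that add atoms: methyltriphenylphosphonium bromide, C[P+](c1ccccc1)(c1ccccc1)c1ccccc1.[Br-]
Why: Wittig methylenation of the lactol through its open aldehyde form; C9 has no α-hydrogen, and the equatorial bromide has no antiperiplanar hydrogen, so elimination should not compete.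

Step 11
Reactants: 18 monocyclic hydroxy alkene
Product: 19 C7 aldehyde
Conditions: Dess–Martin periodinane, NaHCO3, CH2Cl2, 0 °C → rt
Reagents that add atoms: none
Why: Dess–Martin oxidation of the primary alcohol under buffered, non-basic conditions.

Step 12
Reactants: 19 C7 aldehyde
Product: 20 allylic alcohol (C7 carbinol bearing the isopropenyl group C8/C17; C7 epimers)
Conditions: isopropenylmagnesium bromide, THF, −78 °C
Reagents that add atoms: isopropenylmagnesium bromide, C=C(C)[Mg]Br
Why: Grignard 1,2-addition; the C7 centre forms as a mixture and is removed by oxidation in step 14.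

Step 13
Reactants: 20 allylic alcohol
Product: 21 bicyclic allylic alcohol (trans-decalin, C8=C9, C7–OH, C3 equatorial bromide)
Conditions: second-generation Grubbs catalyst RuCl2(=CHPh)(H2IMes)(PCy3) (5 mol %), CH2Cl2, 40 °C
Reagents that add atoms: none
Why: Ring-closing olefin metathesis between the C10 vinyl group and the isopropenyl group closes six-membered ring B at C8=C9 with loss of ethylene, the two arms being equatorial on ring A so that the trans-fused decalin forms without strain.

Step 14
Reactants: 21 bicyclic allylic alcohol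
Product: 22 bicyclic enone (C7 ketone, C8=C9, C17 methyl on C8)
Conditions: Dess–Martin periodinane, NaHCO3, CH2Cl2, rt
Reagents that add atoms: none
Why: Dess–Martin oxidation of the allylic alcohol converges both C7 epimers on one enone.

Step 15
Reactants: 23 (R)-linalool
Product: 24 (R)-3,7-dimethyl-3-(triethylsilyloxy)octa-1,6-diene
Conditions: Et3SiOTf, 2,6-lutidine, CH2Cl2, −78 → 0 °C
Reagents that add atoms: triethylsilyl trifluoromethanesulfonate, CC[Si](CC)(CC)OS(=O)(=O)C(F)(F)F
Why: Silylation of the tertiary alcohol with a silyl triflate; the C13 centre is not touched.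

Step 16
Reactants: 24 (R)-3,7-dimethyl-3-(triethylsilyloxy)octa-1,6-diene
Product: 26 (R)-4-methyl-4-(triethylsilyloxy)hex-5-enal, via ozonide 25 (not isolated)
Conditions: O3 (1 equiv, dye end point), CH2Cl2, −78 °C; then PPh3, −78 °C → rt
Reagents that add atoms: ozone, [O-][O+]=O
Why: Ozonolysis is selective for the electron-rich trisubstituted alkene over the monosubstituted vinyl group next to the quaternary silyloxy carbon.

Step 17
Reactants: 26 (R)-4-methyl-4-(triethylsilyloxy)hex-5-enal
Product: 27 (R)-4-methyl-4-(triethylsilyloxy)hex-5-enoic acid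
Conditions: NaClO2, NaH2PO4, 2-methyl-2-butene, t-BuOH/H2O, 0 °C → rt
Reagents that add atoms: sodium chlorite, [Na+].[O-]Cl=O
Why: Pinnick oxidation, with the hypochlorite by-product scavenged so that the vinyl group is spared.

Step 18
Reactants: 27 (R)-4-methyl-4-(triethylsilyloxy)hex-5-enoic acid
Product: 29 (R)-5-iodo-3-methyl-3-(triethylsilyloxy)pent-1-ene, via thiohydroxamate ester 28 (not isolated)
Conditions: 2-mercaptopyridine N-oxide, DCC, DMAP (cat.), CH2Cl2, 0 °C → rt, dark; then CHI3, PhH, hν (tungsten lamp), 80 °C
Reagents that add atoms: iodoform, IC(I)I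
Why: Barton decarboxylative iodination removes the carboxyl carbon, so the chain ends at C11; the primary 4-pentenyl-type radical does not cyclise before iodine transfer.

Step 19
Reactants: 29 (R)-5-iodo-3-methyl-3-(triethylsilyloxy)pent-1-ene; 22 bicyclic enone
Product: 31 C7 trimethylsilyl enol ether carrying the C11–C16 side chain on C9 (C7=C8), via Grignard reagent 30 (not isolated)
Conditions: 29, Mg, Et2O, rt; then 22, CuBr·SMe2 (10 mol %), Me3SiCl, HMPA, THF, −78 → −40 °C; Et3N
Reagents that add atoms: chlorotrimethylsilane, C[Si](C)(C)Cl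
Why: Copper-catalysed, silyl chloride-accelerated conjugate addition of a Grignard reagent: the organocopper should add to C9 on the face opposite the axial C20 methyl (axial attack, as in cuprate additions to angular-methyl 1-en-3-ones), which sets C9 (R) with the side chain trans to C20, and the enolate is trapped with the C7=C8 double bond in place.

Step 20
Reactants: 31 C7 trimethylsilyl enol ether
Product: 32 C7 enol triflate (C7=C8)
Conditions: CsF, PhNTf2, DME, rt
Reagents that add atoms: N-phenylbis(trifluoromethanesulfonimide), O=S(=O)(N(c1ccccc1)S(=O)(=O)C(F)(F)F)C(F)(F)F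
Why: Fluoride-mediated conversion of a silyl enol ether into the enol triflate keeps the enolate regiochemistry and avoids a strong base near the bromide.

Step 21
Reactants: 32 C7 enol triflate
Product: 33 13-O-triethylsilyl ether of the target
Conditions: Pd(OAc)2 (5 mol %), PPh3, HCO2H, n-Bu3N, DMF, 60 °C
Reagents that add atoms: none
Why: Palladium-catalysed formate reduction of an enol triflate (oxidative addition, formate exchange, decarboxylation, reductive elimination) gives the C7=C8 alkene and leaves the unactivated secondary bromide alone.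

Step 22
Reactants: 33 13-O-triethylsilyl ether of the target
Product: 34 (3R,5S,9S,10S,13R)-3-bromolabda-7,14-dien-13-ol
Conditions: Bu4NF, THF, 0 °C → rt
Reagents that add atoms: none
Why: Fluoride desilylation frees the tertiary allylic alcohol without acid, and the equatorial bromide has no antiperiplanar hydrogen for elimination.

**Compound list**

1 | 3-(tert-butyldimethylsilyloxy)propanal | O=CCCO[Si](C)(C)C(C)(C)C | starting material
2 | 2-(triphenylphosphoranylidene)propanal | CC(C=O)=P(c1ccccc1)(c1ccccc1)c1ccccc1 | starting material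
3 | (E)-5-(tert-butyldimethylsilyloxy)-2-methylpent-2-enal | O=C/C(C)=C/CCO[Si](C)(C)C(C)(C)C | intermediate
4 | (E)-1-(dimethylamino)-3-(tert-butyldimethylsilyloxy)buta-1,3-diene | CN(C)/C=C/C(=C)O[Si](C)(C)C(C)(C)C | starting material
5 | (1S,6R)-2-(dimethylamino)-1-methyl-4-(tert-butyldimethylsilyloxy)-6-[2-(tert-butyldimethylsilyloxy)ethyl]cyclohex-3-ene-1-carbaldehyde (amino-bearing C2 unassigned) | CN(C)C1C=C(O[Si](C)(C)C(C)(C)C)C[C@@H](CCO[Si](C)(C)C(C)(C)C)[C@]1(C)C=O | intermediate
6 | (4S,5R)-4-formyl-4-methyl-5-[2-(tert-butyldimethylsilyloxy)ethyl]cyclohex-2-en-1-one | CC(C)(C)[Si](C)(C)OCC[C@@H]1CC(=O)C=C[C@]1(C=O)C | intermediate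
7 | (4S,5R)-4-formyl-5-(2-hydroxyethyl)-4-methylcyclohex-2-en-1-one | OCC[C@@H]1CC(=O)C=C[C@]1(C=O)C | intermediate
8 | (4aR,8aS)-1-hydroxy-8a-methyl-1,3,4,4a,5,8a-hexahydro-6H-isochromen-6-one (trans-fused lactol, anomers) | O=C1C=C[C@@]2(C)C(O)OCC[C@@H]2C1 | intermediate
9 | (4aR,8aS)-8a-methyl-4,4a,5,8a-tetrahydro-1H-isochromene-1,6(3H)-dione | O=C1C=C[C@@]2(C)C(=O)OCC[C@@H]2C1 | intermediate
10 | 5,8a-dimethyl analogue of 9 (C4 monomethyl, epimers at that carbon; ring fusion as in 9) | O=C1C=C[C@@]2(C)C(=O)OCC[C@@H]2C1C | intermediate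
11 | (4aR,8aR)-5,5,8a-trimethyl-4,4a,5,8a-tetrahydro-1H-isochromene-1,6(3H)-dione | O=C1C=C[C@@]2(C)C(=O)OCC[C@@H]2C1(C)C | intermediate
12 | lithium C2=C3 enolate of the saturated keto lactone (ring fusion as in 11) | [Li]OC1=CC[C@@]2(C)C(=O)OCC[C@@H]2C1(C)C | intermediate
13 | C2=C3 enol triflate: 5,5,8a-trimethyl-1-oxo-3,4,4a,5,8,8a-hexahydro-1H-isochromen-6-yl trifluoromethanesulfonate (ring fusion as in 11) | FC(F)(F)S(=O)(=O)OC1=CC[C@@]2(C)C(=O)OCC[C@@H]2C1(C)C | intermediate
14 | 6-bromo-5,5,8a-trimethyl-3,4,4a,5,8,8a-hexahydro-1H-isochromen-1-one (ring fusion as in 11) | BrC1=CC[C@@]2(C)C(=O)OCC[C@@H]2C1(C)C | intermediate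
15 | 6-bromo-5,5,8a-trimethyloctahydro-1H-isochromen-1-one (trans-fused; bromine equatorial, labdane C3 R) | Br[C@@H]1CC[C@@]2(C)C(=O)OCC[C@@H]2C1(C)C | intermediate
16 | 6-bromo-5,5,8a-trimethyloctahydro-1H-isochromen-1-ol (lactol of 15, anomers) | Br[C@@H]1CC[C@@]2(C)C(O)OCC[C@@H]2C1(C)C | intermediate
17 | open form of 16: cyclohexane with C10 (methyl, formyl), C5 (2-hydroxyethyl, trans to formyl), C4 gem-dimethyl, C3 equatorial bromide | Br[C@@H]1CC[C@@](C)(C=O)[C@H](CCO)C1(C)C | intermediate
18 | same ring with C10 (methyl, vinyl) and C5 2-hydroxyethyl trans to vinyl | Br[C@@H]1CC[C@@](C)(C=C)[C@H](CCO)C1(C)C | intermediate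
19 | C7 aldehyde of 18 (C5 bears CH2CHO) | Br[C@@H]1CC[C@@](C)(C=C)[C@H](CC=O)C1(C)C | intermediate
20 | allylic alcohol: C5 bears CH2CH(OH)C(CH3)=CH2 (C7 epimers) | Br[C@@H]1CC[C@@](C)(C=C)[C@H](CC(O)C(C)=C)C1(C)C | intermediate
21 | trans-decalin allylic alcohol: 3-bromo-4,4,8,10-tetramethyl skeleton, C8=C9, C7–OH (C7 epimers), 3R | Br[C@@H]1CC[C@@]2(C)C=C(C)C(O)C[C@@H]2C1(C)C | intermediate
22 | trans-decalin enone: C7 ketone, C8=C9, C17 methyl on C8, 3R equatorial bromide | Br[C@@H]1CC[C@@]2(C)C=C(C)C(=O)C[C@@H]2C1(C)C | intermediate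
23 | (R)-linalool | C=C[C@](C)(O)CCC=C(C)C | starting material
24 | (R)-3,7-dimethyl-3-(triethylsilyloxy)octa-1,6-diene | C=C[C@](C)(O[Si](CC)(CC)CC)CCC=C(C)C | intermediate
25 | ozonide (1,2,4-trioxolane) of the trisubstituted alkene of 24 | C=C[C@](C)(O[Si](CC)(CC)CC)CCC1OOC(C)(C)O1 | intermediate
26 | (R)-4-methyl-4-(triethylsilyloxy)hex-5-enal | C=C[C@](C)(O[Si](CC)(CC)CC)CCC=O | intermediate
27 | (R)-4-methyl-4-(triethylsilyloxy)hex-5-enoic acid | C=C[C@](C)(O[Si](CC)(CC)CC)CCC(=O)O | intermediate
28 | 2-thioxopyridin-1(2H)-yl ester of 27 | C=C[C@](C)(O[Si](CC)(CC)CC)CCC(=O)On1ccccc1=S | intermediate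
29 | (R)-5-iodo-3-methyl-3-(triethylsilyloxy)pent-1-ene | C=C[C@](C)(O[Si](CC)(CC)CC)CCI | intermediate
30 | [(R)-3-methyl-3-(triethylsilyloxy)pent-4-en-1-yl]magnesium iodide | C=C[C@](C)(O[Si](CC)(CC)CC)CC[Mg]I | intermediate
31 | C7 trimethylsilyl enol ether (C7=C8) with the 13-O-triethylsilyl side chain on C9, trans to C20 | Br[C@@H]1CC[C@@]2(C)[C@@H](CC[C@@](C)(O[Si](CC)(CC)CC)C=C)C(C)=C(O[Si](C)(C)C)C[C@@H]2C1(C)C | intermediate
32 | C7 enol triflate (C7=C8) of the same skeleton | Br[C@@H]1CC[C@@]2(C)[C@@H](CC[C@@](C)(O[Si](CC)(CC)CC)C=C)C(C)=C(OS(=O)(=O)C(F)(F)F)C[C@@H]2C1(C)C | intermediate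
33 | 13-O-triethylsilyl ether of the target | Br[C@@H]1CC[C@@]2(C)[C@@H](CC[C@@](C)(O[Si](CC)(CC)CC)C=C)C(C)=CC[C@@H]2C1(C)C | intermediate
34 | (3R,5S,9S,10S,13R)-3-bromolabda-7,14-dien-13-ol (CNP0210577.1) | C=C[C@](C)(O)CC[C@H]1C(C)=CC[C@@H]2C(C)(C)[C@H](Br)CC[C@]21C | target

**Step count**

Total: 22 steps. Longest linear sequence: 18 steps (steps 1–14 and 19–22); the side chain takes 4 steps (15–18).

**Steps most likely to fail**

Step 2. The C=C cycloaddition at the trisubstituted, only hydrogen-bond-activated enal may be too slow at the temperature needed for face control, so that hetero-Diels–Alder addition at the formyl C=O and erosion of enantioselectivity take over. The fallback replaces catalyst control by an auxiliary on the diene nitrogen and runs the cycloaddition thermally; it sets out from 3 and comes back at 6. (E)-4-Methoxybut-3-en-2-one is condensed with (2R,5R)-2,5-diphenylpyrrolidine to (E)-4-[(2R,5R)-2,5-diphenylpyrrolidin-1-yl]but-3-en-2-one F1, which KN(SiMe3)2 and TBSCl in THF at −78 °C convert into (E)-1-[(2R,5R)-2,5-diphenylpyrrolidin-1-yl]-3-(tert-butyldimethylsilyloxy)buta-1,3-diene F2. F2 and 3 are warmed in toluene without any hydrogen-bond donor, where the normal C=C mode is expected, to the auxiliary-bearing cycloadduct F3. Brief treatment with cold dilute aqueous HCl in THF releases 6 and the recoverable amine; the auxiliary antipode is chosen for the required face.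

Step 19. Conjugate addition at the neopentyl C9 of the α-methyl enone may be slow, so that 1,2-addition, enolisation and loss of the Grignard reagent compete. The fallback forms the C9–C11 bond by a sigmatropic rearrangement; it sets out from 22 and comes back at 33, bypassing 31 and 32. Reduction with NaBH4 and CeCl3·7H2O in MeOH (axial hydride delivery) should give the pseudoequatorial C7 allylic alcohol F7. Mitsunobu esterification with acid 27 (PPh3, diisopropyl azodicarboxylate) inverts C7 to the pseudoaxial C7 ester of acid 27 F8. KN(SiMe3)2 and Me3SiCl in THF, −78 °C → rt, trigger an Ireland–Claisen rearrangement that forms C9–C11 on the face of the C7–O bond (anti to C20) and moves the alkene to C7=C8, giving the C11 carboxylic acid F9. Barton reductive decarboxylation (2-mercaptopyridine N-oxide, DCC; t-BuSH, hν) then gives 33.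

Step 8. Hydrogen-atom transfer to the hindered trisubstituted bromoalkene may be slow, and addition in the wrong sense gives a β-bromo radical that loses bromine. The fallback makes the same C3 α-bromo radical from a gem-dibromide; it sets out from 11 and comes back at 15, bypassing 13 and 14. Hydrogenation of 11 (H2, Pd/C, EtOAc) gives the saturated keto lactone F4, and N2H4·H2O in EtOH gives its hydrazone F5. CuBr2 and LiOt-Bu in THF convert F5 into the C3 gem-dibromide F6. Bu3SnH (1.05 equiv) with AIBN in benzene at 80 °C removes one bromine, and the C3 radical takes hydrogen on the axial face to give 15.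

**Further compounds**

F1 | step 2 | (E)-4-[(2R,5R)-2,5-diphenylpyrrolidin-1-yl]but-3-en-2-one | CC(=O)/C=C/N1[C@@H](c2ccccc2)CC[C@@H]1c1ccccc1
F2 | step 2 | (E)-1-[(2R,5R)-2,5-diphenylpyrrolidin-1-yl]-3-(tert-butyldimethylsilyloxy)buta-1,3-diene | C=C(O[Si](C)(C)C(C)(C)C)/C=C/N1[C@@H](c2ccccc2)CC[C@@H]1c1ccccc1
F3 | step 2 | auxiliary-bearing cycloadduct (analogue of 5 with the diphenylpyrrolidine in place of NMe2) | c1ccccc1[C@H]1CC[C@H](c2ccccc2)N1C1C=C(O[Si](C)(C)C(C)(C)C)C[C@@H](CCO[Si](C)(C)C(C)(C)C)[C@]1(C)C=O
F4 | step 8 | saturated keto lactone (5,5,8a-trimethylhexahydro-1H-isochromene-1,6-dione, trans-fused) | O=C1CC[C@@]2(C)C(=O)OCC[C@@H]2C1(C)C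
F5 | step 8 | hydrazone of F4 | NN=C1CC[C@@]2(C)C(=O)OCC[C@@H]2C1(C)C
F6 | step 8 | C3 gem-dibromide (6,6-dibromo-5,5,8a-trimethyloctahydro-1H-isochromen-1-one) | BrC1(Br)CC[C@@]2(C)C(=O)OCC[C@@H]2C1(C)C
F7 | step 19 | pseudoequatorial C7 allylic alcohol (OH cis to C20) | Br[C@@H]1CC[C@@]2(C)C=C(C)[C@H](O)C[C@@H]2C1(C)C
F8 | step 19 | pseudoaxial C7 ester of acid 27 | Br[C@@H]1CC[C@@]2(C)C=C(C)[C@@H](OC(=O)CC[C@@](C)(O[Si](CC)(CC)CC)C=C)C[C@@H]2C1(C)C
F9 | step 19 | C11 carboxylic acid from the Ireland–Claisen rearrangement (C11 epimers) | Br[C@@H]1CC[C@@]2(C)[C@@H](C(C(=O)O)C[C@@](C)(O[Si](CC)(CC)CC)C=C)C(C)=CC[C@@H]2C1(C)C
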